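**Retrosynthetic overview**

- Scolopendrine ⇐ transfer hydrogenolysis of the trichloroethyl-masked 8-sulfate of the O-benzyl quinolinone ⇐ TFA treatment (loss of the N-dimethoxybenzyl group, elimination of MeOH across C3–C4) ⇐ sulfation of the free C8–OH of an N-dimethoxybenzyl 3,3-dimethoxy-3,4-dihydroquinolin-2-one.
- Feature used: on the carbocycle the oxygen-bearing C8 lies between the nitrogen-bearing C8a and the benzyl-bearing C7. This is the pattern left when a 5-benzylfuran closes onto a terminal ynamide: the N-carbon becomes C8a and the alkyne CH becomes C8–OH.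
- Key disconnection: C4a–C8a, C7–C8 and C8–O, all made in one gold(I) furan–ynamide cycloisomerisation of a furan-tethered N-ethynyl amide.
- Ring order: furan (bought) → lactam ring first (C-attack of furan C2), then the benzene ring (oxepine/arene oxide) in the same step → pyridone aromatised later by loss of MeOH.
- Precursor ⇐ N-ethynylation of the secondary amide ⇐ aminolysis of the ketal ester ⇐ C-alkylation of the methyl dimethoxyacetate enolate with the furfuryl bromide ⇐ furfuryl alcohol ⇐ Suzuki coupling of 5-(chloromethyl)furfural with the arylboronic acid.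

Key step: step 6

Remark: the target has no stereocentre, so no enantiomer has to be chosen; the only stereodefined species on the route is the transient racemic arene oxide 13.
Remark: aryl hydrogen sulfates are written in the acid form of the target SMILES; the final product would be isolated as its ammonium salt and the acid set free by a cold pass through an H+ exchange resin.

**Route**

Step 1
Reactants: 1 5-(chloromethyl)furan-2-carbaldehyde; 2 [4-(benzyloxy)-3-methoxyphenyl]boronic acid
Product: 3 5-[4-(benzyloxy)-3-methoxybenzyl]furan-2-carbaldehyde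
Conditions: Pd(OAc)2 (2 mol%), PPh3 (4 mol%), K3PO4, toluene, 80 °C
Reagents that add atoms: none
Why: Suzuki–Miyaura sp3–sp2 coupling of a benzylic-type (furfuryl) chloride, in which the 5-formyl group restrains ionisation of the chloride while oxidative addition to Pd(0) stays easy, and neither the aldehyde nor the benzyl ether reacts with the boronic acid under phosphate in toluene.

Step 2
Reactants: 3 5-[4-(benzyloxy)-3-methoxybenzyl]furan-2-carbaldehyde
Product: 4 {5-[4-(benzyloxy)-3-methoxybenzyl]furan-2-yl}methanol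
Conditions: NaBH4, MeOH/THF, 0 °C
Reagents that add atoms: none
Why: Borohydride reduction of an aryl aldehyde to the primary alcohol, to which furan, diarylmethane and benzyl ether are inert.

Step 3
Reactants: 4 {5-[4-(benzyloxy)-3-methoxybenzyl]furan-2-yl}methanol; 5 methyl 2,2-dimethoxyacetate
Product: 7 methyl 3-{5-[4-(benzyloxy)-3-methoxybenzyl]furan-2-yl}-2,2-dimethoxypropanoate, via furfuryl bromide 6 (not isolated)
Conditions: PBr3, Et2O, −10 °C, cold filtration through K2CO3; then added to 5 + LDA, THF/DMPU, −78 → −20 °C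
Reagents that add atoms: none
Why: Bromination of the furfuryl alcohol with PBr3 and SN2 C-alkylation of an ester enolate, in which the lithium enolate of methyl dimethoxyacetate acts as a glyoxylate acyl-anion equivalent and delivers the α-keto ester directly as its dimethyl ketal, so that no acid ketalisation of a furyl enol ether is needed and the quaternary product cannot be alkylated again.

Step 4
Reactants: 7 methyl 3-{5-[4-(benzyloxy)-3-methoxybenzyl]furan-2-yl}-2,2-dimethoxypropanoate; 8 2,4-dimethoxybenzylamine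
Product: 9 3-{5-[4-(benzyloxy)-3-methoxybenzyl]furan-2-yl}-N-(2,4-dimethoxybenzyl)-2,2-dimethoxypropanamide
Conditions: AlMe3, toluene, 0 → 60 °C; Rochelle salt work-up
Reagents that add atoms: none
Why: Weinreb aminolysis, in which the dimethylaluminium amide of 8 attacks the α,α-dialkoxy-activated methyl ester, which has no α-hydrogen to enolise, while ketal, furan and benzyl ether tolerate the reagent.

Step 5
Reactants: 9 3-{5-[4-(benzyloxy)-3-methoxybenzyl]furan-2-yl}-N-(2,4-dimethoxybenzyl)-2,2-dimethoxypropanamide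
Product: 11 3-{5-[4-(benzyloxy)-3-methoxybenzyl]furan-2-yl}-N-(2,4-dimethoxybenzyl)-N-ethynyl-2,2-dimethoxypropanamide, via C-silyl ynamide 10 (not isolated)
Conditions: KHMDS, toluene, 0 °C; Me3SiC≡C–I(Ph)OTf, 0 °C → rt; then TBAF, wet THF, 0 °C
Reagents that add atoms: [(trimethylsilyl)ethynyl](phenyl)iodonium triflate, C[Si](C)(C)C#C[I+]c1ccccc1.[O-]S(=O)(=O)C(F)(F)F
Why: N-alkynylation of a potassium amidate with an alkynyl(phenyl)iodonium salt (conjugate addition at the β-carbon, loss of iodobenzene, 1,2-silyl shift of the alkylidene carbene) followed by fluoride C-desilylation, the standard entry to terminal ynamides, the amide N–H being the only proton acidic enough for one equivalent of KHMDS.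

Step 6
Reactants: 11 3-{5-[4-(benzyloxy)-3-methoxybenzyl]furan-2-yl}-N-(2,4-dimethoxybenzyl)-N-ethynyl-2,2-dimethoxypropanamide
Product: 14 7-[4-(benzyloxy)-3-methoxybenzyl]-1-(2,4-dimethoxybenzyl)-8-hydroxy-3,3-dimethoxy-3,4-dihydroquinolin-2(1H)-one, via oxepine 12 (not isolated), via arene oxide 13 (not isolated)
Conditions: [JohnPhosAu(NCMe)]SbF6 (3 mol%), CH2Cl2, 4 Å MS, rt
Reagents that add atoms: none
Why: Gold(I) π-activates the terminal ynamide as a keteniminium-like species and furan C2 attacks the nitrogen-bearing alkyne carbon (6-exo-dig closure of the lactam ring, C4a–C8a), the gem-dimethoxy carbon and the amide rotamer with the slim alkynyl group syn to C3 holding the two ends together. The resulting cyclopropyl gold carbenoid opens the furan to a (Z)-dienone gold carbene whose ketone oxygen closes onto the carbene carbon (C8–O) to give oxepine 12, and disrotatory 6π-electrocyclisation of 12 closes the carbocycle (C7–C8) as arene oxide 13. Oxide 13 opens at C7, where the cation is tertiary and conjugated to the nitrogen on C8a, and loss of the C8 proton gives the phenol, so the furan oxygen ends on C8 and the former 5-benzyl group on C7. This is the gold-catalysed furan–yne phenol synthesis in its known furan–ynamide form, here with the tether acyl group as the acceptor on nitrogen. No stereocentre has to be controlled, because the two centres of 13 vanish on aromatisation. The selectivity needed is regiochemical (OH on C8, not on C5 or C7) and is secured by the ynamide polarisation, which sends furan C2 to the N-bearing carbon, and by the substituted, N-conjugated C7 terminus of the arene oxide.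

Step 7
Reactants: 14 7-[4-(benzyloxy)-3-methoxybenzyl]-1-(2,4-dimethoxybenzyl)-8-hydroxy-3,3-dimethoxy-3,4-dihydroquinolin-2(1H)-one
Product: 15 7-[4-(benzyloxy)-3-methoxybenzyl]-1-(2,4-dimethoxybenzyl)-3,3-dimethoxy-2-oxo-1,2,3,4-tetrahydroquinolin-8-yl 2,2,2-trichloroethyl sulfate
Conditions: NaHMDS, THF, −78 °C; Cl3CCH2OSO2Cl, −78 → 0 °C
Reagents that add atoms: 2,2,2-trichloroethyl chlorosulfate, ClS(=O)(=O)OCC(Cl)(Cl)Cl
Why: O-sulfonylation of the sodium phenoxide with an alkyl chlorosulfate, the C8 hydroxyl being the only acidic and nucleophilic site of 14, which installs the sulfate as a trichloroethyl diester that is stable to acid and to chromatography.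

Step 8
Reactants: 15 7-[4-(benzyloxy)-3-methoxybenzyl]-1-(2,4-dimethoxybenzyl)-3,3-dimethoxy-2-oxo-1,2,3,4-tetrahydroquinolin-8-yl 2,2,2-trichloroethyl sulfate
Product: 17 7-[4-(benzyloxy)-3-methoxybenzyl]-3-methoxy-2-oxo-1,2-dihydroquinolin-8-yl 2,2,2-trichloroethyl sulfate, via N-benzylated quinolinone 16 (not isolated)
Conditions: TFA/CH2Cl2 (1:1), 1,3-dimethoxybenzene (5 equiv), rt → 40 °C
Reagents that add atoms: none
Why: Acidolysis in two events, E1 loss of methanol from the ketal through the 3-methoxy oxocarbenium ion to the aromatic quinolinone 16, then SN1 N-debenzylation (helped by the peri sulfate) with Friedel–Crafts capture of the dimethoxybenzyl cation by 1,3-dimethoxybenzene, while the sulfate diester is acid-stable and any partial loss of the O-benzyl group would converge in step 9.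

Step 9
Reactants: 17 7-[4-(benzyloxy)-3-methoxybenzyl]-3-methoxy-2-oxo-1,2-dihydroquinolin-8-yl 2,2,2-trichloroethyl sulfate
Product: 19 scolopendrine, via O-benzyl sulfate 18 (not isolated)
Conditions: 10% Pd/C, HCO2NH4, MeOH, rt
Reagents that add atoms: none
Why: Catalytic transfer hydrogenolysis, in which Pd/formate first cleaves the trichloroethyl ester reductively (C–Cl insertion, β-elimination of the sulfate monoester) and then hydrogenolyses the benzyl ether under neutral conditions that the aryl sulfate, the diarylmethane and the quinolinone should survive.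

**Compound list**

1 | 5-(chloromethyl)furan-2-carbaldehyde | O=Cc1ccc(CCl)o1 | starting material
2 | [4-(benzyloxy)-3-methoxyphenyl]boronic acid | COc1cc(B(O)O)ccc1OCc1ccccc1 | starting material
3 | 5-[4-(benzyloxy)-3-methoxybenzyl]furan-2-carbaldehyde | O=Cc1ccc(Cc2ccc(OCc3ccccc3)c(OC)c2)o1 | intermediate
4 | {5-[4-(benzyloxy)-3-methoxybenzyl]furan-2-yl}methanol | OCc1ccc(Cc2ccc(OCc3ccccc3)c(OC)c2)o1 | intermediate
5 | methyl 2,2-dimethoxyacetate | COC(OC)C(=O)OC | starting material
6 | 2-[4-(benzyloxy)-3-methoxybenzyl]-5-(bromomethyl)furan | BrCc1ccc(Cc2ccc(OCc3ccccc3)c(OC)c2)o1 | intermediate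
7 | methyl 3-{5-[4-(benzyloxy)-3-methoxybenzyl]furan-2-yl}-2,2-dimethoxypropanoate | COC(=O)C(OC)(OC)Cc1ccc(Cc2ccc(OCc3ccccc3)c(OC)c2)o1 | intermediate
8 | 2,4-dimethoxybenzylamine | COc1ccc(CN)c(OC)c1 | starting material
9 | 3-{5-[4-(benzyloxy)-3-methoxybenzyl]furan-2-yl}-N-(2,4-dimethoxybenzyl)-2,2-dimethoxypropanamide | COc1ccc(CNC(=O)C(OC)(OC)Cc2ccc(Cc3ccc(OCc4ccccc4)c(OC)c3)o2)c(OC)c1 | intermediate
10 | 3-{5-[4-(benzyloxy)-3-methoxybenzyl]furan-2-yl}-N-(2,4-dimethoxybenzyl)-2,2-dimethoxy-N-[(trimethylsilyl)ethynyl]propanamide | COc1ccc(CN(C#C[Si](C)(C)C)C(=O)C(OC)(OC)Cc2ccc(Cc3ccc(OCc4ccccc4)c(OC)c3)o2)c(OC)c1 | intermediate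
11 | 3-{5-[4-(benzyloxy)-3-methoxybenzyl]furan-2-yl}-N-(2,4-dimethoxybenzyl)-N-ethynyl-2,2-dimethoxypropanamide | C#CN(Cc1ccc(OC)cc1OC)C(=O)C(OC)(OC)Cc1ccc(Cc2ccc(OCc3ccccc3)c(OC)c2)o1 | intermediate
12 | oxepine valence tautomer: N-(2,4-dimethoxybenzyl)-3,3-dimethoxy-3,4-dihydropyridin-2-one fused to an oxepine whose oxygen bridges the future C7 (benzyl-bearing) and C8 (CH) | COc1ccc(CN2C(=O)C(OC)(OC)CC3=CC=C(Cc4ccc(OCc5ccccc5)c(OC)c4)OC=C32)c(OC)c1 | intermediate
13 | 7-[4-(benzyloxy)-3-methoxybenzyl]-1-(2,4-dimethoxybenzyl)-7,8-epoxy-3,3-dimethoxy-3,4,7,8-tetrahydroquinolin-2(1H)-one (arene oxide, cis-fused, racemic; one enantiomer drawn) | COc1ccc(CN2C(=O)C(OC)(OC)CC3=C2[C@H]4O[C@@]4(Cc5ccc(OCc6ccccc6)c(OC)c5)C=C3)c(OC)c1 | intermediate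
14 | 7-[4-(benzyloxy)-3-methoxybenzyl]-1-(2,4-dimethoxybenzyl)-8-hydroxy-3,3-dimethoxy-3,4-dihydroquinolin-2(1H)-one | COc1ccc(CN2C(=O)C(OC)(OC)Cc3ccc(Cc4ccc(OCc5ccccc5)c(OC)c4)c(O)c32)c(OC)c1 | intermediate
15 | 7-[4-(benzyloxy)-3-methoxybenzyl]-1-(2,4-dimethoxybenzyl)-3,3-dimethoxy-2-oxo-1,2,3,4-tetrahydroquinolin-8-yl 2,2,2-trichloroethyl sulfate | COc1ccc(CN2C(=O)C(OC)(OC)Cc3ccc(Cc4ccc(OCc5ccccc5)c(OC)c4)c(OS(=O)(=O)OCC(Cl)(Cl)Cl)c32)c(OC)c1 | intermediate
16 | 7-[4-(benzyloxy)-3-methoxybenzyl]-1-(2,4-dimethoxybenzyl)-3-methoxy-2-oxo-1,2-dihydroquinolin-8-yl 2,2,2-trichloroethyl sulfate | COc1ccc(Cn2c(=O)c(OC)cc3ccc(Cc4ccc(OCc5ccccc5)c(OC)c4)c(OS(=O)(=O)OCC(Cl)(Cl)Cl)c32)c(OC)c1 | intermediate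
17 | 7-[4-(benzyloxy)-3-methoxybenzyl]-3-methoxy-2-oxo-1,2-dihydroquinolin-8-yl 2,2,2-trichloroethyl sulfate | COc1cc(Cc2ccc3cc(OC)c(=O)[nH]c3c2OS(=O)(=O)OCC(Cl)(Cl)Cl)ccc1OCc1ccccc1 | intermediate
18 | 7-[4-(benzyloxy)-3-methoxybenzyl]-3-methoxy-2-oxo-1,2-dihydroquinolin-8-yl hydrogen sulfate | COc1cc(Cc2ccc3cc(OC)c(=O)[nH]c3c2OS(=O)(=O)O)ccc1OCc1ccccc1 | intermediate
19 | scolopendrine, 7-(4-hydroxy-3-methoxybenzyl)-3-methoxy-2-oxo-1,2-dihydroquinolin-8-yl hydrogen sulfate | COc1cc(Cc2ccc3cc(OC)c(=O)[nH]c3c2OS(=O)(=O)O)ccc1O | target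

**Step count**

Total steps: 9. Longest linear sequence: 9 (steps 1–9; compounds 2, 5 and 8 enter as bought materials).

**Steps most likely to fail**

Step 6. The gold-activated alkyne may be captured by the amide carbonyl oxygen (5-endo-dig O-cyclisation to an oxazolium, possibly with loss of the dimethoxybenzyl cation), or the ynamide may be hydrated before the furan attacks. Opening of the arene oxide at the wrong carbon would also displace the benzyl group. Fallback, from 7 back to 17: the benzannulation is run on the N-sulfonyl ynamide, the class on which the furan–ynamide reaction is established, and the lactam carbonyl is introduced afterwards. Ester 7 with methanolic ammonia should give the primary amide F1, LiAlH4 the primary amine F2 and TsCl/Et3N the sulfonamide F3. Alkynylation as in step 5 gives the C-silyl ynamide F4 and, after fluoride, the terminal N-tosyl ynamide F5, which gold(I) should isomerise to the 1-tosyl-1,2,3,4-tetrahydroquinolin-8-ol F6. Acid (TsOH, toluene) then eliminates methanol and t-BuOK expels p-toluenesulfinate to give the 3-methoxyquinolin-8-ol F7. mCPBA gives the N-oxide F8, and the acetic anhydride rearrangement of the N-oxide with methanolysis of the acetates gives the 8-hydroxyquinolin-2(1H)-one F9. O-Sulfonylation of F9 with trichloroethyl chlorosulfate (Et3N, DMAP) returns to 17.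

Step 5. The hindered amidate may attack the iodonium salt through oxygen or too slowly, and the N-acyl ynamide may be cleaved at the acyl–nitrogen bond during desilylation. Fallback, from 9 back to 11: amide 9 is vinylated with trichloroethylene (Cs2CO3, DMF, 50 °C; dichloroacetylene formed in situ) to the (E)-1,2-dichloroenamide F10. PhLi (THF, −78 °C) eliminates HCl to the chloroynamide F11 and exchanges its chlorine for lithium, and protonation of the lithium acetylide gives 11 without any silyl group to remove.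

Step 3. The electron-rich furfuryl bromide may ionise and polymerise before C–C bond formation, and the dialkoxyacetate enolate may undergo Claisen self-condensation. Fallback, from 3 (with 5) back to 7: aldol addition of the same lithium enolate to aldehyde 3 gives the racemic β-hydroxy ester F12. Thiocarbonyldiimidazole converts it into the O-(imidazol-1-ylthiocarbonyl) derivative F13, and Barton–McCombie reduction (Bu3SnH, AIBN, toluene, 80 °C) through the furfuryl radical returns to 7 without any furfuryl halide.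

**Further compounds**

F1 | step 6 | 3-{5-[4-(benzyloxy)-3-methoxybenzyl]furan-2-yl}-2,2-dimethoxypropanamide | NC(=O)C(OC)(OC)Cc1ccc(Cc2ccc(OCc3ccccc3)c(OC)c2)o1
F2 | step 6 | 3-{5-[4-(benzyloxy)-3-methoxybenzyl]furan-2-yl}-2,2-dimethoxypropan-1-amine | NCC(OC)(OC)Cc1ccc(Cc2ccc(OCc3ccccc3)c(OC)c2)o1
F3 | step 6 | N-(3-{5-[4-(benzyloxy)-3-methoxybenzyl]furan-2-yl}-2,2-dimethoxypropyl)-4-methylbenzenesulfonamide | Cc1ccc(cc1)S(=O)(=O)NCC(OC)(OC)Cc1ccc(Cc2ccc(OCc3ccccc3)c(OC)c2)o1
F4 | step 6 | N-(3-{5-[4-(benzyloxy)-3-methoxybenzyl]furan-2-yl}-2,2-dimethoxypropyl)-4-methyl-N-[(trimethylsilyl)ethynyl]benzenesulfonamide | Cc1ccc(cc1)S(=O)(=O)N(C#C[Si](C)(C)C)CC(OC)(OC)Cc1ccc(Cc2ccc(OCc3ccccc3)c(OC)c2)o1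
F5 | step 6 | N-(3-{5-[4-(benzyloxy)-3-methoxybenzyl]furan-2-yl}-2,2-dimethoxypropyl)-N-ethynyl-4-methylbenzenesulfonamide | Cc1ccc(cc1)S(=O)(=O)N(C#C)CC(OC)(OC)Cc1ccc(Cc2ccc(OCc3ccccc3)c(OC)c2)o1
F6 | step 6 | 7-[4-(benzyloxy)-3-methoxybenzyl]-3,3-dimethoxy-1-tosyl-1,2,3,4-tetrahydroquinolin-8-ol | Cc1ccc(cc1)S(=O)(=O)N1CC(OC)(OC)Cc2ccc(Cc3ccc(OCc4ccccc4)c(OC)c3)c(O)c21
F7 | step 6 | 7-[4-(benzyloxy)-3-methoxybenzyl]-3-methoxyquinolin-8-ol | COc1cnc2c(O)c(Cc3ccc(OCc4ccccc4)c(OC)c3)ccc2c1
F8 | step 6 | 7-[4-(benzyloxy)-3-methoxybenzyl]-3-methoxyquinolin-8-ol 1-oxide | COc1c[n+]([O-])c2c(O)c(Cc3ccc(OCc4ccccc4)c(OC)c3)ccc2c1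
F9 | step 6 | 7-[4-(benzyloxy)-3-methoxybenzyl]-8-hydroxy-3-methoxyquinolin-2(1H)-one | COc1cc(Cc2ccc3cc(OC)c(=O)[nH]c3c2O)ccc1OCc1ccccc1
F10 | step 5 | 3-{5-[4-(benzyloxy)-3-methoxybenzyl]furan-2-yl}-N-[(E)-1,2-dichlorovinyl]-N-(2,4-dimethoxybenzyl)-2,2-dimethoxypropanamide | Cl/C=C(/Cl)N(Cc1ccc(OC)cc1OC)C(=O)C(OC)(OC)Cc1ccc(Cc2ccc(OCc3ccccc3)c(OC)c2)o1
F11 | step 5 | 3-{5-[4-(benzyloxy)-3-methoxybenzyl]furan-2-yl}-N-(chloroethynyl)-N-(2,4-dimethoxybenzyl)-2,2-dimethoxypropanamide | ClC#CN(Cc1ccc(OC)cc1OC)C(=O)C(OC)(OC)Cc1ccc(Cc2ccc(OCc3ccccc3)c(OC)c2)o1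
F12 | step 3 | methyl 3-{5-[4-(benzyloxy)-3-methoxybenzyl]furan-2-yl}-3-hydroxy-2,2-dimethoxypropanoate (racemic) | COC(=O)C(OC)(OC)C(O)c1ccc(Cc2ccc(OCc3ccccc3)c(OC)c2)o1
F13 | step 3 | methyl 3-{5-[4-(benzyloxy)-3-methoxybenzyl]furan-2-yl}-3-[(1H-imidazol-1-ylcarbonothioyl)oxy]-2,2-dimethoxypropanoate (racemic) | COC(=O)C(OC)(OC)C(OC(=S)n1ccnc1)c1ccc(Cc2ccc(OCc3ccccc3)c(OC)c2)o1
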